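**Plan**

- Retrosynthesis: both oxepanone C=O groups go back to carbinols. The left half is cut at the oxepane O–CMe2 bond and at the bond from the methyl-bearing quaternary carbon to the CH that carries the CH2CH2 link. The link is cut at CH2–CH (made as an sp3–sp2 bond). The right half is cut at its own O–CMe2 and C(CH3)–C(OH) bonds.
- Enabling feature: in the left bicycle the ring oxygen spans the CMe2 carbon and the ring CH–O, and the neighbouring quaternary C–CH3 is bonded to the CH bearing the CH2CH2 link, which sits beside the exocyclic C=CH2. This is the footprint of a 1,5-diepoxide chain ending in an allylsilane.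
- Forward, right half: geranyl bromide → propargylsilane diepoxide → oxepane and cyclohexane in one cascade (exocyclic allene) → ketone → α-methyl ketone → methylene → spiro-epoxide → vinyl carbinol.
- Forward, left chain and end game: geranyl bromide → enyne → iodo-allylsilane → diepoxide; B-alkyl Suzuki union; the left oxepane and methylenecyclohexane then close together; desilylation; double oxidation.
- Stereochemistry: the epoxide CH–O centres come from Shi epoxidation with the L-fructose-derived ketone. Each methyl-bearing quaternary carbon is set by inversion in a chair cascade, and the left ring CH by the Z-allylsilane geometry. The tertiary carbinol is set by epoxidation anti to the angular methyl, and the secondary methyl by equatorial alkylation.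

Key step: step 16

Assumption: the L-fructose-derived enantiomer of the Shi ketone (accessible from L-sorbose) and a titrated acetone solution of dimethyldioxirane are treated as available reagents.

Ring locants in the names follow 1-benzoxepine numbering (O1, C2 = CMe2, C3 = carbinol/ketone carbon, C5a = methyl-bearing quaternary carbon, C9a = ring CH–O).

**Right half**

Step 1
Reactants: 1 geranyl bromide [(2E)-1-bromo-3,7-dimethylocta-2,6-diene]; 2 (4-bromobut-1-yn-1-yl)trimethylsilane
Product: 5 (6E)-7,11-dimethyldodeca-6,10-dien-1-yne, via Grignard reagent 3 (not isolated), via silylalkyne 4 (not isolated)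
Conditions: 2, Mg, THF, 40 °C; 1, Li2CuCl4 (3 mol%), THF, −20 → 0 °C; crude 4, K2CO3, MeOH, rt
Reagents that add atoms: none
Why: Copper-catalysed Kochi coupling of a primary alkyl Grignard reagent with an allylic bromide should occur at the CH2Br carbon with the E-alkene untouched, and methanolysis of the alkynyl C–Si bond then frees the terminal alkyne.

Step 2
Reactants: 5 (6E)-7,11-dimethyldodeca-6,10-dien-1-yne; 6 (iodomethyl)trimethylsilane
Product: 8 trimethyl[(7E)-8,12-dimethyltrideca-7,11-dien-2-yn-1-yl]silane, via lithium acetylide 7 (not isolated)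
Conditions: n-BuLi, THF, −78 → 0 °C; 6, THF, 0 °C → reflux
Reagents that add atoms: none
Why: SN2 alkylation of a lithium acetylide with the silicon-activated primary iodide is the standard entry to propargylsilanes.

Step 3
Reactants: 8 trimethyl[(7E)-8,12-dimethyltrideca-7,11-dien-2-yn-1-yl]silane
Product: 9 trimethyl{6-[(2S,3S)-3-{2-[(2S)-3,3-dimethyloxiran-2-yl]ethyl}-3-methyloxiran-2-yl]hex-2-yn-1-yl}silane
Conditions: ent-Shi ketone (0.6 equiv), Oxone, K2CO3, Bu4NHSO4, MeCN/DMM–aq. Na2B4O7/EDTA (pH ≈ 10.5), 0 °C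
Reagents that add atoms: potassium peroxymonosulfate (Oxone), [K+].[O-]S(=O)(=O)OO
Why: Shi asymmetric epoxidation through the spiro dioxirane transition state should oxidise both trisubstituted alkenes from the same enantiotopic face (this ketone enantiomer giving the 2S,3S and 2S oxiranes), while the alkyne and the propargylic C–Si bond are inert to the dioxirane.

Step 4
Reactants: 9 diepoxy propargylsilane
Product: 11 (3S,5aS,9aS)-6-ethenylidene-2,2,5a-trimethyldecahydro-1-benzoxepin-3-ol, via trimethylsilyl ether 10 (not isolated)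
Conditions: TMSOTf (1.2 equiv), 2,6-di-tert-butyl-4-methylpyridine (DTBMP), CH2Cl2, −78 °C; then K2CO3, MeOH, rt
Reagents that add atoms: none
Why: In this known silyl-triflate-promoted oxa-/carbacyclisation cascade the silylated terminal epoxide is opened at its tertiary carbon by the inner epoxide oxygen, and the bicyclic epoxonium ion is opened at the methyl-bearing carbon, with inversion and through a chair, by the propargylsilane (SE2′, 6-exo), which sets the trans ring fusion and the quaternary centre and leaves an exocyclic allene.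

Step 5
Reactants: 11 allenyl oxepanol
Product: 12 tert-butyl{[(3S,5aS,9aS)-6-ethenylidene-2,2,5a-trimethyldecahydro-1-benzoxepin-3-yl]oxy}dimethylsilane
Conditions: TBSOTf, 2,6-lutidine, CH2Cl2, −78 → 0 °C
Reagents that add atoms: tert-butyldimethylsilyl trifluoromethanesulfonate, CC(C)(C)[Si](C)(C)OS(=O)(=O)C(F)(F)F
Why: Silyl triflate/lutidine silylation is reliable for a hindered secondary alcohol next to a quaternary carbon and leaves the allene alone.

Step 6
Reactants: 12 silyl-protected allene
Product: 13 (3S,5aR,9aS)-3-[(tert-butyldimethylsilyl)oxy]-2,2,5a-trimethyloctahydro-1-benzoxepin-6(2H)-one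
Conditions: O3, pyridine (3 equiv), CH2Cl2, −78 °C (Sudan Red 7B end point), N2 purge
Reagents that add atoms: ozone, [O-][O+]=O
Why: Ozonolysis of the only C=C unit, the 1,1-disubstituted allene, cleaves the ring-exocyclic double bond to the cyclohexanone (the two outer carbons leaving as formaldehyde and carbon monoxide) without touching a stereocentre.

Step 7
Reactants: 13 bicyclic ketone
Product: 15 (3S,5aR,7S,9aS)-3-[(tert-butyldimethylsilyl)oxy]-2,2,5a,7-tetramethyloctahydro-1-benzoxepin-6(2H)-one, via lithium enolate 14 (not isolated)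
Conditions: LDA, THF, −78 °C; MeI, −78 → −20 °C
Reagents that add atoms: iodomethane, CI
Why: Enolate alkylation: the ketone can enolise only towards C7 (the other α-carbon is quaternary), and methylation anti to the axial 5a-methyl gives the equatorial 7-methyl (7S), which is also the thermodynamic epimer because the alternative is syn-diaxial to the angular methyl.

Step 8
Reactants: 15 α-methyl ketone
Product: 16 tert-butyldimethyl{[(3S,5aS,7S,9aS)-2,2,5a,7-tetramethyl-6-methylidenedecahydro-1-benzoxepin-3-yl]oxy}silane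
Conditions: Cp2TiMe2 (3 equiv), toluene, 65 °C, dark
Reagents that add atoms: dimethyltitanocene (Petasis reagent), C[Ti](C)(C1C=CC=C1)C1C=CC=C1
Why: Petasis methylenation through Cp2Ti=CH2 is non-basic and suited to hindered, epimerisable ketones, so the 7S centre should be preserved.

Step 9
Reactants: 16 exocyclic alkene
Product: 17 tert-butyldimethylsilyl ether of (3S,5aR,6S,7S,9aS)-2,2,5a,7-tetramethyloctahydro-2H-spiro[1-benzoxepine-6,2'-oxiran]-3-ol (oxirane oxygen axial, anti to the 5a-methyl)
Conditions: dimethyldioxirane (acetone solution), CH2Cl2, 0 °C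
Reagents that add atoms: dimethyldioxirane, CC1(C)OO1
Why: Dioxirane epoxidation of the exocyclic methylene should occur from the face anti to the axial 5a-methyl (axial attack on the chair), placing the oxirane oxygen axial and the CH2 equatorial and so fixing the future tertiary carbinol (6S), in line with the α-face oxidation of exocyclic alkenes that flank an angular methyl in trans-fused decalins.

Step 10
Reactants: 17 spiro-epoxide
Product: 18 (3S,5aR,6S,7S,9aS)-3-[(tert-butyldimethylsilyl)oxy]-6-ethenyl-2,2,5a,7-tetramethyldecahydro-1-benzoxepin-6-ol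
Conditions: Me3S+ I− (5 equiv), n-BuLi (4.8 equiv), THF, −10 °C → rt
Reagents that add atoms: trimethylsulfonium iodide, C[S+](C)C.[I-]
Why: One-carbon homologation of an epoxide to an allylic alcohol with dimethylsulfonium methylide: the ylide opens the oxirane at its CH2, and elimination of dimethyl sulfide from the sulfonium alkoxide gives the vinyl group without touching the C–O bond of the stereocentre.

Step 11
Reactants: 18 vinyl carbinol
Product: 19 triethylsilyl ether of 18, (3S,5aR,6S,7S,9aS)-3-[(tert-butyldimethylsilyl)oxy]-6-ethenyl-2,2,5a,7-tetramethyl-6-[(triethylsilyl)oxy]decahydro-1-benzoxepine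
Conditions: TESOTf, 2,6-lutidine, CH2Cl2, 0 °C → rt
Reagents that add atoms: triethylsilyl trifluoromethanesulfonate, CC[Si](CC)(CC)OS(=O)(=O)C(F)(F)F
Why: A silyl triflate is reactive enough to silylate the hindered tertiary allylic alcohol, which has to be masked before hydroboration and the Lewis-acid cascade.

**Left chain**

Step 12
Reactants: 1 geranyl bromide; 20 trimethyl(prop-1-yn-1-yl)silane
Product: 23 (5E)-6,10-dimethylundeca-5,9-dien-1-yne, via lithiopropyne 21 (not isolated), via silyl dienyne 22 (not isolated)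
Conditions: 20, n-BuLi, THF, −78 → −20 °C; 1, −78 → 0 °C; crude 22, K2CO3, MeOH, rt
Reagents that add atoms: none
Why: The silyl-capped propargyl anion alkylates the allylic bromide at the CH2Br terminus (the silicon suppresses the allenyl pathway), and methanolysis then removes the alkynyl silicon.

Step 13
Reactants: 23 (5E)-6,10-dimethylundeca-5,9-dien-1-yne; 24 (trimethylsilyl)methylmagnesium chloride
Product: 27 [(2Z,5E)-2-(iodomethylidene)-6,10-dimethylundeca-5,9-dien-1-yl]trimethylsilane, via silylmethylcopper 25 (not isolated), via alkenylcopper 26 (not isolated)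
Conditions: 24, CuBr·SMe2, LiBr, THF, −30 → 20 °C; 23, 20 °C; I2, THF, −40 → 0 °C
Reagents that add atoms: iodine, II
Why: Carbocupration of a terminal alkyne is syn and places copper on the terminal carbon, and iodinolysis of the alkenylcopper goes with retention, so CH2SiMe3 and iodine end up cis (Z).

Step 14
Reactants: 27 iodo-allylsilane triene
Product: 28 {(2Z)-2-(iodomethylidene)-4-[(2S,3S)-3-{2-[(2S)-3,3-dimethyloxiran-2-yl]ethyl}-3-methyloxiran-2-yl]butyl}trimethylsilane
Conditions: ent-Shi ketone (0.6 equiv), Oxone (slow addition), K2CO3, Bu4NHSO4, MeCN/DMM–aq. Na2B4O7/EDTA (pH ≈ 10.5), −5 → 0 °C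
Reagents that add atoms: potassium peroxymonosulfate (Oxone), [K+].[O-]S(=O)(=O)OO
Why: Shi asymmetric epoxidation should be selective for the two trialkyl-substituted alkenes, again giving the 2S,3S and 2S oxiranes, because the iodine-bearing alkene is deactivated towards the electrophilic dioxirane.

**Union and end game**

Step 15
Reactants: 19 right-half vinyl carbinol silyl ether; 28 diepoxy alkenyl iodide
Product: 30 trimethyl{(2Z)-2-{2-[(2S,3S)-3-{2-[(2S)-3,3-dimethyloxiran-2-yl]ethyl}-3-methyloxiran-2-yl]ethyl}-5-[(3S,5aR,6S,7S,9aS)-3-[(tert-butyldimethylsilyl)oxy]-2,2,5a,7-tetramethyl-6-[(triethylsilyl)oxy]decahydro-1-benzoxepin-6-yl]pent-2-en-1-yl}silane, via B-alkyl-9-BBN 29 (not isolated)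
Conditions: 19, 9-BBN dimer, THF, rt → 50 °C; aq. Cs2CO3; 28, PdCl2(dppf), AsPh3, DMF, rt
Reagents that add atoms: none
Why: Anti-Markovnikov hydroboration of the vinyl group followed by B-alkyl Suzuki–Miyaura coupling with the alkenyl iodide, which goes with retention of alkene geometry and tolerates trisubstituted epoxides and the allylsilane under mild carbonate base.

Step 16
Reactants: 30 diepoxy (Z)-allylsilane carrying the protected right half
Product: 31 {[(3S,5aS,6R,9aS)-6-{2-[(3S,5aR,6S,7S,9aS)-3-[(tert-butyldimethylsilyl)oxy]-2,2,5a,7-tetramethyl-6-[(triethylsilyl)oxy]decahydro-1-benzoxepin-6-yl]ethyl}-2,2,5a-trimethyl-7-methylidenedecahydro-1-benzoxepin-3-yl]oxy}trimethylsilane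
Conditions: TMSOTf (1.2 equiv), DTBMP (2 equiv), CH2Cl2, −78 °C; Et3N quench
Reagents that add atoms: trimethylsilyl trifluoromethanesulfonate, C[Si](C)(C)OS(=O)(=O)C(F)(F)F
Why: TMSOTf silylates the terminal trisubstituted epoxide, the inner epoxide oxygen attacks its CMe2 carbon to give a bicyclic epoxonium ion, and the allylsilane opens this ion at the methyl-bearing carbon, the β-silyl cation then losing Me3Si+ to leave the exocyclic C=CH2. The closest known reaction type is the silyl-triflate-promoted epoxide-opening oxa-/carbacyclisation cascade terminated by an allylsilane, which gives trans-fused oxepane–cyclohexanes. The oxepane closes by C–O bond formation at CMe2 followed by ring expansion of the epoxonium ion (net 7-endo), and the cyclohexane closes by 6-endo attack of the alkene CH on the epoxonium carbon. The quaternary carbon is set by inversion of the (S)-configured epoxide carbon, the adjacent CH by the chair transition state together with the Z-allylsilane geometry (the CH2CH2 link is trans to the ring-forming chain and so becomes equatorial), and the CH–O centres are carried over unchanged from the epoxides. The step needs attack at the more substituted carbon of each epoxide and alkene formation only at the exocyclic position; tertiary-cation character at both carbons and the β-silicon effect should secure this, while the hindered pyridine base suppresses protodesilylation and the fully ether-protected right half offers no competing nucleophile.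

Step 17
Reactants: 31 tris-silyl ether
Product: 32 (3S,5aS,6R,9aS)-6-{2-[(3S,5aR,6S,7S,9aS)-3,6-dihydroxy-2,2,5a,7-tetramethyldecahydro-1-benzoxepin-6-yl]ethyl}-2,2,5a-trimethyl-7-methylidenedecahydro-1-benzoxepin-3-ol
Conditions: TBAF (6 equiv), THF, rt → 50 °C
Reagents that add atoms: none
Why: Fluoride-mediated desilylation removes the trimethylsilyl, tert-butyldimethylsilyl and tertiary triethylsilyl ethers in one operation and affects neither the exocyclic alkene nor the oxepanes.

Step 18
Reactants: 32 triol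
Product: 33 CNP0218659.1, (5aS,6R,9aS)-6-{2-[(5aR,6S,7S,9aS)-6-hydroxy-2,2,5a,7-tetramethyl-3-oxodecahydro-1-benzoxepin-6-yl]ethyl}-2,2,5a-trimethyl-7-methylideneoctahydro-1-benzoxepin-3(2H)-one
Conditions: Dess–Martin periodinane (3 equiv), CH2Cl2, 0 °C → rt
Reagents that add atoms: none
Why: Dess–Martin oxidation converts both secondary oxepanols into ketones while the tertiary alcohol cannot be oxidised, and no stereocentre is α to either new carbonyl (each is flanked by CMe2 and CH2), so nothing can epimerise.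

**Compound list**

1 | geranyl bromide | CC(C)=CCC/C(C)=C/CBr | starting material
2 | (4-bromobut-1-yn-1-yl)trimethylsilane | C[Si](C)(C)C#CCCBr | starting material
3 | [4-(trimethylsilyl)but-3-yn-1-yl]magnesium bromide | C[Si](C)(C)C#CCC[Mg]Br | intermediate (not isolated)
4 | trimethyl[(6E)-7,11-dimethyldodeca-6,10-dien-1-yn-1-yl]silane | CC(C)=CCC/C(C)=C/CCCC#C[Si](C)(C)C | intermediate (not isolated)
5 | (6E)-7,11-dimethyldodeca-6,10-dien-1-yne | CC(C)=CCC/C(C)=C/CCCC#C | intermediate
6 | (iodomethyl)trimethylsilane | C[Si](C)(C)CI | starting material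
7 | [(6E)-7,11-dimethyldodeca-6,10-dien-1-yn-1-yl]lithium | CC(C)=CCC/C(C)=C/CCCC#C[Li] | intermediate (not isolated)
8 | trimethyl[(7E)-8,12-dimethyltrideca-7,11-dien-2-yn-1-yl]silane | CC(C)=CCC/C(C)=C/CCCC#CC[Si](C)(C)C | intermediate
9 | trimethyl{6-[(2S,3S)-3-{2-[(2S)-3,3-dimethyloxiran-2-yl]ethyl}-3-methyloxiran-2-yl]hex-2-yn-1-yl}silane | C[Si](C)(C)CC#CCCC[C@@H]1O[C@@]1(C)CC[C@@H]1OC1(C)C | intermediate
10 | trimethylsilyl ether of 11 | C=C=C1CCC[C@@H]2OC(C)(C)[C@@H](O[Si](C)(C)C)CC[C@]21C | intermediate (not isolated)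
11 | (3S,5aS,9aS)-6-ethenylidene-2,2,5a-trimethyldecahydro-1-benzoxepin-3-ol | C=C=C1CCC[C@@H]2OC(C)(C)[C@@H](O)CC[C@]21C | intermediate
12 | tert-butyldimethylsilyl ether of 11 | C=C=C1CCC[C@@H]2OC(C)(C)[C@@H](O[Si](C)(C)C(C)(C)C)CC[C@]21C | intermediate
13 | (3S,5aR,9aS)-3-[(tert-butyldimethylsilyl)oxy]-2,2,5a-trimethyloctahydro-1-benzoxepin-6(2H)-one | O=C1CCC[C@@H]2OC(C)(C)[C@@H](O[Si](C)(C)C(C)(C)C)CC[C@]21C | intermediate
14 | lithium enolate of 13 (C6=C7) | [Li]OC1=CCC[C@@H]2OC(C)(C)[C@@H](O[Si](C)(C)C(C)(C)C)CC[C@]21C | intermediate (not isolated)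
15 | (3S,5aR,7S,9aS)-3-[(tert-butyldimethylsilyl)oxy]-2,2,5a,7-tetramethyloctahydro-1-benzoxepin-6(2H)-one | O=C1[C@@H](C)CC[C@@H]2OC(C)(C)[C@@H](O[Si](C)(C)C(C)(C)C)CC[C@]21C | intermediate
16 | tert-butyldimethyl{[(3S,5aS,7S,9aS)-2,2,5a,7-tetramethyl-6-methylidenedecahydro-1-benzoxepin-3-yl]oxy}silane | C=C1[C@@H](C)CC[C@@H]2OC(C)(C)[C@@H](O[Si](C)(C)C(C)(C)C)CC[C@]21C | intermediate
17 | tert-butyldimethylsilyl ether of (3S,5aR,6S,7S,9aS)-2,2,5a,7-tetramethyloctahydro-2H-spiro[1-benzoxepine-6,2'-oxiran]-3-ol | C1O[C@]12[C@@H](C)CC[C@@H]3OC(C)(C)[C@@H](O[Si](C)(C)C(C)(C)C)CC[C@]32C | intermediate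
18 | (3S,5aR,6S,7S,9aS)-3-[(tert-butyldimethylsilyl)oxy]-6-ethenyl-2,2,5a,7-tetramethyldecahydro-1-benzoxepin-6-ol | C=C[C@]1(O)[C@@H](C)CC[C@@H]2OC(C)(C)[C@@H](O[Si](C)(C)C(C)(C)C)CC[C@]21C | intermediate
19 | triethylsilyl ether of 18 | C=C[C@]1(O[Si](CC)(CC)CC)[C@@H](C)CC[C@@H]2OC(C)(C)[C@@H](O[Si](C)(C)C(C)(C)C)CC[C@]21C | intermediate
20 | trimethyl(prop-1-yn-1-yl)silane | CC#C[Si](C)(C)C | starting material
21 | [3-(trimethylsilyl)prop-2-yn-1-yl]lithium | [Li]CC#C[Si](C)(C)C | intermediate (not isolated)
22 | trimethyl[(5E)-6,10-dimethylundeca-5,9-dien-1-yn-1-yl]silane | CC(C)=CCC/C(C)=C/CCC#C[Si](C)(C)C | intermediate (not isolated)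
23 | (5E)-6,10-dimethylundeca-5,9-dien-1-yne | CC(C)=CCC/C(C)=C/CCC#C | intermediate
24 | (trimethylsilyl)methylmagnesium chloride | C[Si](C)(C)C[Mg]Cl | starting material
25 | [(trimethylsilyl)methyl]copper | C[Si](C)(C)C[Cu] | intermediate (not isolated)
26 | alkenylcopper from syn-addition of 25 to 23 (Cu cis to CH2SiMe3) | C[Si](C)(C)C/C(CC/C=C(\C)CCC=C(C)C)=C\[Cu] | intermediate (not isolated)
27 | [(2Z,5E)-2-(iodomethylidene)-6,10-dimethylundeca-5,9-dien-1-yl]trimethylsilane | C[Si](C)(C)C/C(CC/C=C(\C)CCC=C(C)C)=C\I | intermediate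
28 | {(2Z)-2-(iodomethylidene)-4-[(2S,3S)-3-{2-[(2S)-3,3-dimethyloxiran-2-yl]ethyl}-3-methyloxiran-2-yl]butyl}trimethylsilane | C[Si](C)(C)C/C(CC[C@@H]1O[C@@]1(C)CC[C@@H]1OC1(C)C)=C\I | intermediate
29 | B-alkyl-9-BBN adduct of 19 (boron on the terminal carbon) | C1CCC2CCCC1B2CC[C@]3(O[Si](CC)(CC)CC)[C@@H](C)CC[C@@H]4OC(C)(C)[C@@H](O[Si](C)(C)C(C)(C)C)CC[C@]43C | intermediate (not isolated)
30 | diepoxy (Z)-allylsilane carrying the silyl-protected right half (name as in step 15) | C[Si](C)(C)C/C(CC[C@@H]1O[C@@]1(C)CC[C@@H]1OC1(C)C)=C\CC[C@]1(O[Si](CC)(CC)CC)[C@@H](C)CC[C@@H]2OC(C)(C)[C@@H](O[Si](C)(C)C(C)(C)C)CC[C@]21C | intermediate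
31 | full skeleton as left trimethylsilyl, right triethylsilyl and tert-butyldimethylsilyl ether (name as in step 16) | C=C1CC[C@@H]2OC(C)(C)[C@@H](O[Si](C)(C)C)CC[C@@]2(C)[C@@H]1CC[C@]1(O[Si](CC)(CC)CC)[C@@H](C)CC[C@@H]2OC(C)(C)[C@@H](O[Si](C)(C)C(C)(C)C)CC[C@]21C | intermediate
32 | triol (name as in step 17) | C=C1CC[C@@H]2OC(C)(C)[C@@H](O)CC[C@@]2(C)[C@@H]1CC[C@]1(O)[C@@H](C)CC[C@@H]2OC(C)(C)[C@@H](O)CC[C@]21C | intermediate
33 | CNP0218659.1 (name as in step 18) | C=C1CC[C@@H]2OC(C)(C)C(=O)CC[C@@]2(C)[C@@H]1CC[C@]1(O)[C@@H](C)CC[C@@H]2OC(C)(C)C(=O)CC[C@]21C | target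

**Step count**

Total: 18 steps. Longest linear sequence: 15 steps (steps 1–11 and 15–18, from geranyl bromide).

**Steps most likely to fail**

1. Step 16. Capture of the bicyclic epoxonium ion by the allylsilane may lose to protodesilylation, elimination or hydride shift, because the nucleophilic carbon carries a large branched substituent and the right half holds several Lewis-basic oxygens and an acid-sensitive tertiary silyl ether. Fallback: close the left rings before the union on a small substrate, and make the central CH2–CH2 bond by epoxide opening. The fallback sets out from 28 (and uses 17) and returns at 32. Stille coupling of 28 with (tributylstannyl)methanol (Pd(PPh3)4, dioxane, 80 °C) would give (2Z)-5-[(2S,3S)-3-{2-[(2S)-3,3-dimethyloxiran-2-yl]ethyl}-3-methyloxiran-2-yl]-3-[(trimethylsilyl)methyl]pent-2-en-1-ol F1. With TMSOTf/DTBMP at −78 °C the hydroxyl is silylated first to its trimethylsilyl ether F2, which should undergo the same bicyclisation to the bicyclic bis(trimethylsilyl) ether F3. Methanolysis (K2CO3, MeOH) gives (3S,5aS,6R,9aS)-6-(hydroxymethyl)-2,2,5a-trimethyl-7-methylidenedecahydro-1-benzoxepin-3-ol F4, and iodination of the primary hydroxyl (I2, PPh3, imidazole) gives the 6-(iodomethyl) alcohol F5. t-BuLi (3.2 equiv, Et2O/pentane, −78 °C) gives the lithium alkoxide–alkyllithium F6, which with BF3·OEt2 should open spiro-epoxide 17 at its CH2 to the coupled diol mono-silyl ether F7, the tertiary carbinol arising already correctly configured. TBAF then gives 32.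

2. Step 14. The dioxirane may also oxidise the iodine-bearing allylsilane alkene or the iodide, eroding chemoselectivity. Fallback: epoxidise before the alkenyl iodide exists. The fallback sets out from 23 and returns at 28. Shi epoxidation of 23 under the conditions of step 3 (the alkyne is inert) would give (2S,3S)-2-(but-3-yn-1-yl)-3-{2-[(2S)-3,3-dimethyloxiran-2-yl]ethyl}-3-methyloxirane F8. Silylmethylcupration with 25 in THF at ≤ 0 °C, where trisubstituted epoxides are not opened by organocopper reagents, gives the diepoxy alkenylcopper F9, and iodinolysis gives 28.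

3. Step 10. The basic ylide may isomerise the hindered spiro-epoxide to an allylic alkoxide by β-elimination instead of attacking its neopentyl-type CH2. Fallback: build the vinyl group by olefination. The fallback sets out from 16 and returns at 18. Dihydroxylation of 16 (OsO4 cat., NMO, acetone/H2O) from the face anti to the angular methyl would give (3S,5aR,6S,7S,9aS)-3-[(tert-butyldimethylsilyl)oxy]-6-(hydroxymethyl)-2,2,5a,7-tetramethyldecahydro-1-benzoxepin-6-ol F10. Parikh–Doering oxidation of the primary hydroxyl (SO3·pyridine, DMSO, i-Pr2NEt) gives the α-hydroxy aldehyde F11, and Wittig methylenation (Ph3P=CH2, 2.5 equiv, THF) gives 18.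

**Further compounds**

F1 | step 16 | (2Z)-5-[(2S,3S)-3-{2-[(2S)-3,3-dimethyloxiran-2-yl]ethyl}-3-methyloxiran-2-yl]-3-[(trimethylsilyl)methyl]pent-2-en-1-ol | C[Si](C)(C)C/C(CC[C@@H]1O[C@@]1(C)CC[C@@H]1OC1(C)C)=C\CO
F2 | step 16 | trimethylsilyl ether of F1 | C[Si](C)(C)C/C(CC[C@@H]1O[C@@]1(C)CC[C@@H]1OC1(C)C)=C\CO[Si](C)(C)C
F3 | step 16 | bis(trimethylsilyl) ether of F4 | C=C1CC[C@@H]2OC(C)(C)[C@@H](O[Si](C)(C)C)CC[C@@]2(C)[C@@H]1CO[Si](C)(C)C
F4 | step 16 | (3S,5aS,6R,9aS)-6-(hydroxymethyl)-2,2,5a-trimethyl-7-methylidenedecahydro-1-benzoxepin-3-ol | C=C1CC[C@@H]2OC(C)(C)[C@@H](O)CC[C@@]2(C)[C@@H]1CO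
F5 | step 16 | (3S,5aS,6R,9aS)-6-(iodomethyl)-2,2,5a-trimethyl-7-methylidenedecahydro-1-benzoxepin-3-ol | C=C1CC[C@@H]2OC(C)(C)[C@@H](O)CC[C@@]2(C)[C@@H]1CI
F6 | step 16 | lithium alkoxide–alkyllithium from F5 | C=C1CC[C@@H]2OC(C)(C)[C@@H](O[Li])CC[C@@]2(C)[C@@H]1C[Li]
F7 | step 16 | coupled diol, right-half tert-butyldimethylsilyl ether of 32 | C=C1CC[C@@H]2OC(C)(C)[C@@H](O)CC[C@@]2(C)[C@@H]1CC[C@]1(O)[C@@H](C)CC[C@@H]2OC(C)(C)[C@@H](O[Si](C)(C)C(C)(C)C)CC[C@]21C
F8 | step 14 | (2S,3S)-2-(but-3-yn-1-yl)-3-{2-[(2S)-3,3-dimethyloxiran-2-yl]ethyl}-3-methyloxirane | C#CCC[C@@H]1O[C@@]1(C)CC[C@@H]1OC1(C)C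
F9 | step 14 | diepoxy alkenylcopper from syn-addition of 25 to F8 | C[Si](C)(C)C/C(CC[C@@H]1O[C@@]1(C)CC[C@@H]1OC1(C)C)=C\[Cu]
F10 | step 10 | (3S,5aR,6S,7S,9aS)-3-[(tert-butyldimethylsilyl)oxy]-6-(hydroxymethyl)-2,2,5a,7-tetramethyldecahydro-1-benzoxepin-6-ol | OC[C@]1(O)[C@@H](C)CC[C@@H]2OC(C)(C)[C@@H](O[Si](C)(C)C(C)(C)C)CC[C@]21C
F11 | step 10 | (3S,5aR,6S,7S,9aS)-3-[(tert-butyldimethylsilyl)oxy]-6-hydroxy-2,2,5a,7-tetramethyldecahydro-1-benzoxepine-6-carbaldehyde | O=C[C@]1(O)[C@@H](C)CC[C@@H]2OC(C)(C)[C@@H](O[Si](C)(C)C(C)(C)C)CC[C@]21C
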